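Atom labels used throughout: C1 is the ring alkene carbon bearing the exocyclic C7H2, C2 is the alkene CH, C3–C6 are the four oxygenated ring carbons in order, and O3–O7 is the oxygen on the carbon of the same number. PMB is 4-methoxybenzyl. Compound numbers 1–12 are those of the steps and the compound list.

## The problem

Target 12 is one cyclohexene ring (C1=C2) whose four sp3 carbons C3–C6 all carry oxygen, with C7H2 on C1; O5 and O7 are benzoates, while O3, O4 and O6 are free hydroxyls. The stereocentres are contiguous (3R,4R,5R,6R) and read 3,4-cis, 4,5-trans, 5,6-cis, so the ring holds two cis-diols on opposite faces. No ring has to be joined to another; the stereochemical task is the absolute configuration of one cis pair and its relay to the other. A cis-diol at C5/C6 on one face of a cyclohexadiene can send an oxidant to the opposite face of C3=C4, which fixes C3 and C4 together, so only C5 and C6 need outside control. The second task is regiochemical: of five oxygens two are acylated, and O5 must be told apart from its cis neighbour O6 and from O4. Benzoates on such a polyol migrate between neighbouring hydroxyls under base (O5 to O4 or O6, O7 to O6), so the last unmasking cannot be basic; the cyclohexadiene-diol intermediates also lose water to phenols when acidified or warmed. The enabling feature is that C1–C6, with a substituent on C1, unsaturation at C1=C2 and C3=C4 and a cis-diol at C5/C6 next to C1, is the ortho,meta-cis-dihydrodiol of a monosubstituted benzene, which an arene dioxygenase makes from a halobenzene, leaving the halogen on C1 as the handle for C7.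

## Retrosynthesis

12 from 11. The bonds cut are those of two protecting groups: the O3/O4 isopropylidene ketal and the O6 PMB ether. Both fall to acid, so one acidic operation releases 12 without exposing the esters to base. Ending instead with a selective acylation of a free pentol would ask for discrimination among five hydroxyls. The forward step must be mild enough to leave both benzoates where they are.

11 from 8 and 9. Both ester C–O bonds (O5–CO and O7–CO) are cut at once, back to diol 8 and two equivalents of benzoyl chloride 9; the 7-O-monobenzoate 10 is passed through in the flask. In 8 the only free hydroxyls are the two that must be acylated, so the forward reaction needs no selectivity. This shifts the whole regiochemical burden to an earlier point: O6 must be masked and O5 free.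

8 from 6 and 7. The C1–C7 bond is cut to vinyl iodide 6 and (tributylstannyl)methanol 7. A Stille coupling delivers C7 at the alcohol oxidation level in one step, where carbonylation and reduction would take two. Placing it before benzoylation means no allylic ester is present when palladium is used. The iodide also serves earlier, because it deactivates C1=C2 towards oxidation.

6 from 5 from 4. The C3–O and C4–O bonds are cut to diene 4; triol 5 is the primary product and ketalisation of its cis pair gives 6. A cis-dihydroxylation is preferred over epoxidation and opening, which would give a trans pair. The forward reaction must choose C3=C4 over the iodoalkene and attack anti to O5 and O6. The later ketalisation must take the cis O3/O4 pair and leave the trans-disposed O5–H alone.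

4 from 3 from 2. The two C–O bonds to the acetal carbon are cut. A plain isopropylidene ketal on O5/O6 would protect both oxygens alike and would later have to be removed beside a second, identical ketal, with nothing to tell O5 from O6. A 4-methoxybenzylidene acetal (3) instead can be opened by hydride so that one oxygen keeps a PMB ether and the other is freed. That costs two steps, and the PMB group leaves in the final acid step at no extra cost. The forward opening must put the ether on O6.

2 from 1. The C5–O and C6–O bonds are cut and the ring is rearomatised, which leads to iodobenzene 1. This removes both externally controlled stereocentres and all skeletal complexity in one move. The forward step is an enzymatic cis-dioxygenation that must pick the bond next to iodine and one enantiotopic face.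

## Roads not taken

Alternative 1: Intramolecular Morita–Baylis–Hillman closure.
- Cut and key step: the cut is the C1–C6 bond. An open-chain (Z)-enoate aldehyde A1 would carry C3–C5 from a chiral-pool pentose as an O3,O4-acetonide and an O5-PMB ether. Trimethylphosphine would add in conjugate fashion to C2, the ester enolate would bond from C1 to the aldehyde carbon C6, and expulsion of the phosphine would regenerate C1=C2, giving cyclohexenecarboxylate A2 with a free O6 hydroxyl.
- Merits: C3–C5 come from the chiral pool without a biocatalyst. C7 is in the molecule as an ester, so tin and osmium are avoided. O5 and O6 are already different when the ring closes, which is better than the chosen plan, where that takes two steps (2 to 3 to 4) and a regioselective acetal opening.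
- Weak points: C6 is formed under substrate control only and must come out cis to O5. The α-alkoxy aldehyde can epimerise at C5 or eliminate under the nucleophilic catalyst, and enoates are sluggish acceptors. A1 with three different protecting groups needs about seven steps from the sugar. After A2 come O6 protection, ester reduction, PMB removal, dibenzoylation and deprotection.
- Comparison: this is roughly twice the length of the chosen plan. The chosen plan sets two stereocentres with absolute control in its first step, relays the other two by substrate control and needs eight steps in all.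

Alternative 2: Asymmetric epoxidation of a quinone monoketal.
- Cut and key step: the C4–O and C5–O bonds are introduced as an epoxide on the achiral quinone monoketal A3, which already carries the O7 benzoate. A hydroperoxide and base under a chiral cinchona-derived ammonium phase-transfer catalyst would epoxidise the C4=C5 enone bond to give A4. The C4–O bond stays, and the C5–O bond is later displaced by benzoate with inversion.
- Merits: the route is fully chemical and catalytic in chirality, starts from a flat aromatic precursor and never has to install O7. In those respects it is at least as good as the chosen plan.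
- Weak points: only C4 is set for good in the key step. C5 then depends on a regioselective opening of an α-keto epoxide. C6 and C3 each need a diastereoselective carbonyl reduction, the second after ketal hydrolysis. The benzoate must survive alkaline peroxide, and epoxy enones of this kind aromatise readily.
- Comparison: that makes four separate selectivity events. The chosen plan has one enzymatic step and one osmylation with a well-understood facial preference, and no ketone reductions.

Alternative 3: Biomimetic conjugate opening of a 1,6-epoxy-2-ene.
- Cut and key step: the C3–O bond is cut. In vinyl epoxide A5 (O4 tert-butyl carbonate, O5 and O7 benzoates), BF3·OEt2 would ionise the tertiary allylic C1–O bond. The carbonate carbonyl oxygen would close onto C3 with loss of isobutene, giving the cis-fused 3,4-cyclic carbonate A6 with the alkene at C1=C2 and O6 free.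
- Merits: A6 has both benzoates in place and O6 revealed by the opening itself. This is the most direct answer to the O5/O6 problem and better than the chosen plan on that point.
- Weak points: A5 already has four stereocentres, one a fully substituted epoxide carbon, so the difficulty is moved rather than removed. The O7 benzoate can compete as neighbouring group at C1. The last step would have to hydrolyse a cyclic carbonate beside two benzoates, which are the basic conditions under which the esters migrate or cleave.
- Comparison: the chosen plan ends in acid, which the esters tolerate, and starts from a commodity arene.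

Key step: step 1

Assumption: acetal 3 is carried as the mixture of epimers at its acetal carbon; this is harmless because that carbon becomes the CH2 of the PMB ether in step 3.

## Route

Step 1
Reactants: 1 iodobenzene
Product: 2 (1S,2S)-3-iodocyclohexa-3,5-diene-1,2-diol
Conditions: E. coli JM109 (pDTG601) whole cells expressing toluene dioxygenase (IPTG-induced), glucose, mineral salts medium, air, pH 7, 35 °C; 1 fed neat in portions; EtOAc extraction
Reagents that add atoms: dioxygen, O=O
Why: Toluene dioxygenase is a three-component Rieske non-heme iron enzyme: electrons from NADH travel through a reductase and a ferredoxin to the [2Fe-2S] cluster of the oxygenase, whose mononuclear divalent iron activates O2 and passes both of its atoms to the C5–C6 bond of the bound arene in one suprafacial event. Neither an arene oxide nor a carbocation is released, which is why the diol is cis and does not rearrange to a phenol. The closest known reaction type is this very one, whole-cell arene cis-dihydroxylation of monohalobenzenes by recombinant Escherichia coli carrying the tod genes. The step closes no ring; it turns the arene into a cyclohexadiene. C5 and C6 (1S and 2S in the numbering of 2) are set by the active site alone, which holds a monosubstituted benzene with its substituent in a fixed pocket and shows one face of the ortho,meta bond to the iron-bound oxygen. The step needs the bond next to iodine, one enantiomer and no further oxidation: the first two are properties of the enzyme for halogens of this size, and the third is secured by a host that lacks the cis-diol dehydrogenase, so 2 accumulates instead of going on to a catechol. Slow feeding answers the toxicity of 1 to the cells, and neutral pH answers the readiness of 2 to dehydrate.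

Step 2
Reactants: 2 (1S,2S)-3-iodocyclohexa-3,5-diene-1,2-diol
Product: 3 (3aS,7aS)-4-iodo-2-(4-methoxyphenyl)-3a,7a-dihydro-1,3-benzodioxole (O5,O6-acetal, both epimers at the acetal carbon)
Conditions: 4-MeOC6H4CH(OMe)2, CSA (cat.), CH2Cl2, −20 °C; Et3N quench
Reagents that add atoms: 4-methoxybenzaldehyde dimethyl acetal, COC(OC)c1ccc(OC)cc1
Why: Acid-catalysed transacetalisation of a cis-1,2-diol gives the cis-fused 2-aryl-1,3-dioxolane; low temperature and a basic quench are used because 2 loses water to iodophenols under acid. No ring stereocentre is touched.

Step 3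
Reactants: 3 (3aS,7aS)-4-iodo-2-(4-methoxyphenyl)-3a,7a-dihydro-1,3-benzodioxole
Product: 4 (1S,6S)-5-iodo-6-[(4-methoxyphenyl)methoxy]cyclohexa-2,4-dien-1-ol (O6-PMB, O5–H free)
Conditions: i-Bu2AlH, CH2Cl2, −78 to −40 °C; aq. potassium sodium tartrate
Reagents that add atoms: none
Why: Reductive opening of a 4-methoxybenzylidene acetal by a Lewis-acidic aluminium hydride, a standard way from a cyclic aryl acetal of a 1,2-diol to its mono-PMB ether. Aluminium should bind the more accessible and more basic O5 (O6 sits beside the C–I carbon), the acetal C–O5 bond ionises to the O6 oxocarbenium ion and hydride reduces it, leaving PMB on O6 and O5–H free; the vinyl iodide and diene are inert at this temperature.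

Step 4
Reactants: 4 (1S,6S)-5-iodo-6-[(4-methoxyphenyl)methoxy]cyclohexa-2,4-dien-1-ol
Product: 5 (1S,2R,3R,6S)-5-iodo-6-[(4-methoxyphenyl)methoxy]cyclohex-4-ene-1,2,3-triol (O3–H, O4–H, O5–H free; O6-PMB)
Conditions: OsO4 (cat.), NMO, acetone/H2O, 0 °C to rt
Reagents that add atoms: osmium tetroxide, O=[Os](=O)(=O)=O; N-methylmorpholine N-oxide, C[N+]1([O-])CCOCC1; water, O
Why: Catalytic osmylation with an amine N-oxide reoxidant: the suprafacial [3+2] addition of OsO4 should take the electron-richer disubstituted C3=C4 bond and leave the iodine-bearing C1=C2 bond alone. Attack is expected on the face opposite the allylic O5–H and the O6-PMB group (the usual anti preference of osmylation next to an allylic oxygen), which sets C3 and C4 cis to each other and trans to O5.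

Step 5
Reactants: 5 (1S,2R,3R,6S)-5-iodo-6-[(4-methoxyphenyl)methoxy]cyclohex-4-ene-1,2,3-triol
Product: 6 (3aS,4S,5S,7aR)-6-iodo-5-[(4-methoxyphenyl)methoxy]-2,2-dimethyl-3a,4,5,7a-tetrahydro-1,3-benzodioxol-4-ol (O3,O4-acetonide; O5–H free; O6-PMB)
Conditions: Me2C(OMe)2, PPTS (cat.), acetone, rt
Reagents that add atoms: 2,2-dimethoxypropane, COC(C)(C)OC
Why: Acid-catalysed ketalisation under thermodynamic control: the cis O3/O4 pair closes to a cis-fused dioxolane, whereas the trans O4/O5 pair would need a strained trans-fused one, so O5–H stays free. The PMB ether tolerates the weak acid.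

Step 6
Reactants: 6 (3aS,4S,5S,7aR)-6-iodo-5-[(4-methoxyphenyl)methoxy]-2,2-dimethyl-3a,4,5,7a-tetrahydro-1,3-benzodioxol-4-ol; 7 (tributylstannyl)methanol
Product: 8 (3aS,4R,5R,7aR)-6-(hydroxymethyl)-5-[(4-methoxyphenyl)methoxy]-2,2-dimethyl-3a,4,5,7a-tetrahydro-1,3-benzodioxol-4-ol (O5–H and O7–H free)
Conditions: Pd(PPh3)4 (cat.), 1,4-dioxane (degassed), 100 °C
Reagents that add atoms: none
Why: Stille cross-coupling: zerovalent palladium inserts into the C1–I bond, the hydroxymethyl group is transferred from tin in preference to butyl, and reductive elimination forms C1–C7 with the alkene in place. Free hydroxyls are tolerated, and no allylic ester is yet present to ionise on palladium.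

Step 7
Reactants: 8 (3aS,4R,5R,7aR)-6-(hydroxymethyl)-5-[(4-methoxyphenyl)methoxy]-2,2-dimethyl-3a,4,5,7a-tetrahydro-1,3-benzodioxol-4-ol; 9 benzoyl chloride
Product: 11 [(3aR,4R,5R,7aR)-4-(benzoyloxy)-5-[(4-methoxyphenyl)methoxy]-2,2-dimethyl-3a,4,5,7a-tetrahydro-1,3-benzodioxol-6-yl]methyl benzoate, via 7-O-monobenzoate 10 (not isolated)
Conditions: BzCl (2.5 equiv), pyridine, DMAP (cat.), CH2Cl2, 0 °C to rt
Reagents that add atoms: benzoyl chloride (the second equivalent of 9, which acylates 10 at O5), O=C(Cl)c1ccccc1
Why: Acylation with nucleophilic catalysis by DMAP: the only free hydroxyls of 8 are the primary allylic O7–H, which takes the first equivalent of 9 and gives 10, and the secondary O5–H, which takes the second, so exhaustive benzoylation needs no selectivity. No stereocentre is involved.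

Step 8
Reactants: 11 [(3aR,4R,5R,7aR)-4-(benzoyloxy)-5-[(4-methoxyphenyl)methoxy]-2,2-dimethyl-3a,4,5,7a-tetrahydro-1,3-benzodioxol-6-yl]methyl benzoate
Product: 12 [(3R,4R,5R,6R)-5-(benzoyloxy)-3,4,6-trihydroxycyclohex-1-en-1-yl]methyl benzoate (CNP0198957.3)
Conditions: TFA/CH2Cl2/H2O (5:4:1), anisole, 0 °C to rt
Reagents that add atoms: none
Why: Acidolysis: trifluoroacetic acid cleaves the PMB ether by loss of the 4-methoxybenzyl cation, which anisole captures in a Friedel–Crafts alkylation, and hydrolyses the isopropylidene ketal to acetone. Benzoates should neither cleave nor migrate appreciably in cold aqueous acid, and no stereocentre is touched, so 12 keeps the 3R,4R,5R,6R configuration.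

## Compound list

1 | iodobenzene | Ic1ccccc1 | starting material
2 | (1S,2S)-3-iodocyclohexa-3,5-diene-1,2-diol | IC1=CC=C[C@H](O)[C@@H]1O | intermediate
3 | (3aS,7aS)-4-iodo-2-(4-methoxyphenyl)-3a,7a-dihydro-1,3-benzodioxole (epimers at C2) | IC1=CC=C[C@H](OC2c3ccc(OC)cc3)[C@@H]1O2 | intermediate
4 | (1S,6S)-5-iodo-6-[(4-methoxyphenyl)methoxy]cyclohexa-2,4-dien-1-ol | IC1=CC=C[C@H](O)[C@@H]1OCc2ccc(OC)cc2 | intermediate
5 | (1S,2R,3R,6S)-5-iodo-6-[(4-methoxyphenyl)methoxy]cyclohex-4-ene-1,2,3-triol | IC1=C[C@@H](O)[C@@H](O)[C@H](O)[C@@H]1OCc2ccc(OC)cc2 | intermediate
6 | (3aS,4S,5S,7aR)-6-iodo-5-[(4-methoxyphenyl)methoxy]-2,2-dimethyl-3a,4,5,7a-tetrahydro-1,3-benzodioxol-4-ol | IC1=C[C@H]2OC(C)(C)O[C@H]2[C@H](O)[C@@H]1OCc3ccc(OC)cc3 | intermediate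
7 | (tributylstannyl)methanol | OC[Sn](CCCC)(CCCC)CCCC | starting material
8 | (3aS,4R,5R,7aR)-6-(hydroxymethyl)-5-[(4-methoxyphenyl)methoxy]-2,2-dimethyl-3a,4,5,7a-tetrahydro-1,3-benzodioxol-4-ol | OCC1=C[C@H]2OC(C)(C)O[C@H]2[C@H](O)[C@@H]1OCc3ccc(OC)cc3 | intermediate
9 | benzoyl chloride | O=C(Cl)c1ccccc1 | starting material
10 | [(3aS,4R,5R,7aR)-4-hydroxy-5-[(4-methoxyphenyl)methoxy]-2,2-dimethyl-3a,4,5,7a-tetrahydro-1,3-benzodioxol-6-yl]methyl benzoate (7-O-monobenzoate, not isolated) | O=C(OCC1=C[C@H]2OC(C)(C)O[C@H]2[C@H](O)[C@@H]1OCc3ccc(OC)cc3)c4ccccc4 | intermediate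
11 | [(3aR,4R,5R,7aR)-4-(benzoyloxy)-5-[(4-methoxyphenyl)methoxy]-2,2-dimethyl-3a,4,5,7a-tetrahydro-1,3-benzodioxol-6-yl]methyl benzoate | O=C(OCC1=C[C@H]2OC(C)(C)O[C@H]2[C@H](OC(=O)c3ccccc3)[C@@H]1OCc4ccc(OC)cc4)c5ccccc5 | intermediate
12 | [(3R,4R,5R,6R)-5-(benzoyloxy)-3,4,6-trihydroxycyclohex-1-en-1-yl]methyl benzoate | O=C(OCC1=C[C@@H](O)[C@@H](O)[C@H](OC(=O)c2ccccc2)[C@@H]1O)c1ccccc1 | target

## Step count and risks

Total step count: 8. Longest linear sequence: 8 steps (1 to 12); 7 and 9 are bought.

Step 1 (key step).
- Risk: low productivity and loss of product. Iodobenzene is a slower and more toxic substrate for the cells than the lighter halobenzenes, and the diol dehydrates to iodophenols during isolation if the broth turns acidic.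
- Fallback: the sequence sets out from a different arene in place of 1 and rejoins at 8. Bromobenzene F1 is fed to the same cells to give (1S,2S)-3-bromocyclohexa-3,5-diene-1,2-diol F2. The chemistry of steps 2–5 then gives bromo acetal F3, bromo dienol F4, bromo triol F5 and bromo acetonide F6. The vinyl bromide F6 is coupled with 7 under Stille conditions with a more electron-rich catalyst (Pd2(dba)3, P(t-Bu)3) to give 8.

Step 3.
- Risk: opening of the acetal in the wrong sense, leaving PMB on O5. The two acetal oxygens differ only by the neighbouring C–I carbon, and the two epimers of 3 may not behave alike.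
- Fallback: from 2 back to 4 by sequential protection. The hydroxyl remote from iodine is silylated with thexyldimethylsilyl chloride and imidazole to give silyl ether F7. O6 is then alkylated with 4-methoxybenzyl 2,2,2-trichloroacetimidate and catalytic La(OTf)3 to give silyl PMB diether F8. Bu4NF removes the silyl group to give 4.

Step 4.
- Risk: erosion of facial selectivity. The free allylic O5–H can hydrogen-bond to the oxidant and draw some of it to the same face, and the monocyclic diene is less biased than a bicyclic one.
- Fallback: from 3 back to 6 by changing the order. The rigid bicyclic acetal 3 is osmylated on its convex face to give diol F9, which is ketalised to bis-acetal F10. The aryl acetal is then opened with i-Bu2AlH, the isopropylidene ketal being far less reactive, to give 6.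

Step 6.
- Risk: slow transfer of the sp3 hydroxymethyl group from tin, so that butyl transfer, protodeiodination or homocoupling compete; tin residues may also complicate purification of polar 8.
- Fallback: from 6 back to 8 without tin. Palladium-catalysed methoxycarbonylation (Pd(OAc)2, PPh3, CO, MeOH, Et3N) gives methyl ester F11, and reduction with i-Bu2AlH gives 8.

Step 8.
- Risk: benzoyl migration (O5 to O6 or O4, O7 to O6) once the hydroxyls are free, and re-alkylation by the 4-methoxybenzyl cation; both become more likely as the acid gets stronger and the time longer.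
- Fallback: from 11 to 12 in two milder operations. Oxidative removal of the PMB ether with DDQ in buffered wet CH2Cl2 gives alcohol F12, and the ketal is then hydrolysed with aqueous acetic acid to give 12.

## Further compounds

F1 | step 1 | bromobenzene | Brc1ccccc1
F2 | step 1 | (1S,2S)-3-bromocyclohexa-3,5-diene-1,2-diol | BrC1=CC=C[C@H](O)[C@@H]1O
F3 | step 1 | (3aS,7aS)-4-bromo-2-(4-methoxyphenyl)-3a,7a-dihydro-1,3-benzodioxole (epimers at C2) | BrC1=CC=C[C@H](OC2c3ccc(OC)cc3)[C@@H]1O2
F4 | step 1 | (1S,6S)-5-bromo-6-[(4-methoxyphenyl)methoxy]cyclohexa-2,4-dien-1-ol | BrC1=CC=C[C@H](O)[C@@H]1OCc2ccc(OC)cc2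
F5 | step 1 | (1S,2R,3R,6S)-5-bromo-6-[(4-methoxyphenyl)methoxy]cyclohex-4-ene-1,2,3-triol | BrC1=C[C@@H](O)[C@@H](O)[C@H](O)[C@@H]1OCc2ccc(OC)cc2
F6 | step 1 | (3aS,4S,5S,7aR)-6-bromo-5-[(4-methoxyphenyl)methoxy]-2,2-dimethyl-3a,4,5,7a-tetrahydro-1,3-benzodioxol-4-ol | BrC1=C[C@H]2OC(C)(C)O[C@H]2[C@H](O)[C@@H]1OCc3ccc(OC)cc3
F7 | step 3 | (1S,6S)-6-{[(2,3-dimethylbutan-2-yl)dimethylsilyl]oxy}-2-iodocyclohexa-2,4-dien-1-ol (O5 silyl ether of 2) | IC1=CC=C[C@H](O[Si](C)(C)C(C)(C)C(C)C)[C@@H]1O
F8 | step 3 | {[(1S,6S)-5-iodo-6-[(4-methoxyphenyl)methoxy]cyclohexa-2,4-dien-1-yl]oxy}(2,3-dimethylbutan-2-yl)dimethylsilane (O5 silyl, O6 PMB) | IC1=CC=C[C@H](O[Si](C)(C)C(C)(C)C(C)C)[C@@H]1OCc2ccc(OC)cc2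
F9 | step 4 | (3aS,4R,5R,7aS)-7-iodo-2-(4-methoxyphenyl)-3a,4,5,7a-tetrahydro-1,3-benzodioxole-4,5-diol (epimers at C2) | IC1=C[C@@H](O)[C@@H](O)[C@H](OC2c3ccc(OC)cc3)[C@@H]1O2
F10 | step 4 | O3,O4-isopropylidene ketal of F9 (O5,O6-(4-methoxybenzylidene) acetal retained) | IC1=C[C@H]2OC(C)(C)O[C@H]2[C@H](OC3c4ccc(OC)cc4)[C@@H]1O3
F11 | step 6 | methyl (3aR,6R,7R,7aS)-7-hydroxy-6-[(4-methoxyphenyl)methoxy]-2,2-dimethyl-3a,6,7,7a-tetrahydro-1,3-benzodioxole-5-carboxylate | COC(=O)C1=C[C@H]2OC(C)(C)O[C@H]2[C@H](O)[C@@H]1OCc3ccc(OC)cc3
F12 | step 8 | [(3aR,4R,5R,7aR)-4-(benzoyloxy)-5-hydroxy-2,2-dimethyl-3a,4,5,7a-tetrahydro-1,3-benzodioxol-6-yl]methyl benzoate | O=C(OCC1=C[C@H]2OC(C)(C)O[C@H]2[C@H](OC(=O)c3ccccc3)[C@@H]1O)c4ccccc4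
A1 | alternative 1 | ethyl (Z)-enoate aldehyde with O3,O4-isopropylidene, O5-PMB and C6 as the aldehyde | CCOC(=O)/C=C\[C@H]1OC(C)(C)O[C@H]1[C@H](OCc2ccc(OC)cc2)C=O
A2 | alternative 1 | ethyl cyclohexenecarboxylate with O3,O4-isopropylidene, O5-PMB and free O6 hydroxyl | CCOC(=O)C1=C[C@H]2OC(C)(C)O[C@H]2[C@H](OCc2ccc(OC)cc2)[C@@H]1O
A3 | alternative 2 | (3,3-dimethoxy-6-oxocyclohexa-1,4-dien-1-yl)methyl benzoate | O=C(OCC1=CC(OC)(OC)C=CC1=O)c1ccccc1
A4 | alternative 2 | 4,5-epoxy enone monoketal of A3 | O=C(OCC1=CC(OC)(OC)[C@H]2O[C@H]2C1=O)c1ccccc1
A5 | alternative 3 | 1,6-epoxy-2-ene with O4 tert-butyl carbonate and O5, O7 benzoates | O=C(OC[C@@]12C=C[C@@H](OC(=O)OC(C)(C)C)[C@H](OC(=O)c3ccccc3)[C@@H]1O2)c4ccccc4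
A6 | alternative 3 | 3,4-cyclic carbonate of 12 | O=C(OCC1=C[C@H]2OC(=O)O[C@H]2[C@H](OC(=O)c2ccccc2)[C@@H]1O)c1ccccc1
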